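## Retrosynthetic overview

- Hypholomine B is the dehydrodimer of hispidin. Ring A is the fused 2-pyrone, ring B the pendant 4-hydroxy-2-pyrone, ring C the dihydrofuran, ring D the catechol on C-2 and ring E the catechol of the styryl group (furo[3,2-c]pyran-4-one numbering).
- Ring C is cut at O-1–C-2 and at C-3–C-3a. This gives two differently protected hispidins: a 3-diazopyran-2,4-dione (rings A and E) and a styrylpyrone (rings B and D). In the forward direction, asymmetric carbene transfer builds a temporary spirocyclopropane, and its strain-driven opening closes O-1–C-2.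
- The enabling feature is twofold. C-2 is benzylic and para to an oxygen of ring D, so it can carry a quinoid cation. O-1 is the enol oxygen of the vinylogous acid O-1–C-7a=C-3a–C-4=O of ring A. The O-1–C-2 bond therefore forms spontaneously, reversibly and trans.
- Both partners come from one styrylpyrone, made from triacetic acid lactone (rings A and B) and protected 3,4-dihydroxybenzaldehyde (rings D and E).
- Rings A, B, D and E are bought. The cyclopropane is temporary. Ring C is formed last.

Key step: step 7

The sense of induction of Rh2(NTTL)4 on this substrate class cannot be derived from precedent. The catalyst is defined as the enantiomer that exposes the Si face of the alkene carbon next to ring B.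

(TBS = tert-butyldimethylsilyl)

## Route

Step 1
Reactants: 1 3,4-dihydroxybenzaldehyde
Product: 2 3,4-bis(tert-butyldimethylsilyloxy)benzaldehyde
Conditions: TBSCl (2.4 equiv), imidazole, DMF, rt
Reagents that add atoms: tert-butyldimethylsilyl chloride, CC(C)(C)[Si](C)(C)Cl
Why: Standard imidazole-promoted O-silylation of phenols; the aryl TBS ethers survive the strong base of step 2 and later keep ring D a donor.

Step 2
Reactants: 2 3,4-bis(tert-butyldimethylsilyloxy)benzaldehyde; 3 4-hydroxy-6-methyl-2H-pyran-2-one (triacetic acid lactone)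
Product: 4 rac-6-{2-[3,4-bis(tert-butyldimethylsilyloxy)phenyl]-2-hydroxyethyl}-4-hydroxy-2H-pyran-2-one
Conditions: 3, LiN(i-Pr)2 (commercial solution, 2.3 equiv), THF–DMPU, −78 to −20 °C; 2, −78 °C; 1 M HCl
Reagents that add atoms: none
Why: Aldol addition of the O,C-dianion of triacetic acid lactone, which reacts at its more basic C-6 methyl carbanion; the carbinol centre is racemic and is erased in step 3.

Step 3
Reactants: 4 rac-aldol adduct
Product: 5 6-{(E)-2-[3,4-bis(tert-butyldimethylsilyloxy)phenyl]ethenyl}-4-hydroxy-2H-pyran-2-one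
Conditions: p-TsOH·H2O (10 mol %), toluene (0.02 M), 80 °C
Reagents that add atoms: none
Why: Acid-catalysed E1 dehydration through the para-silyloxybenzyl cation should give the fully conjugated, thermodynamically preferred E-alkene, and high dilution suppresses Friedel-Crafts capture of the cation by C-3 of a second pyrone.

Step 4
Reactants: 5 bis-TBS styrylpyrone
Product: 6 6-{(E)-2-[3,4-bis(tert-butyldimethylsilyloxy)phenyl]ethenyl}-2-oxo-2H-pyran-4-yl acetate
Conditions: Ac2O (1.2 equiv), pyridine, CH2Cl2, 0 °C
Reagents that add atoms: acetic anhydride, CC(=O)OC(C)=O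
Why: O-Acylation of the vinylogous acid (no DMAP, so no O-to-C acyl shift); the acetyl group removes the O–H bond that a carbene would insert into and lowers the nucleophilicity of C-3 of ring B.

Step 5
Reactants: 5 bis-TBS styrylpyrone
Product: 9 hispidin 3',4'-diacetate, via hispidin 7 (not isolated), via hispidin triacetate 8 (not isolated)
Conditions: KHF2, MeOH, rt; evaporate; Ac2O (excess), pyridine, 0 °C to rt; then MeOH, rt
Reagents that add atoms: acetic anhydride, CC(=O)OC(C)=O
Why: Fluoride cleavage of the phenolic silyl ethers and peracetylation are followed by chemoselective methanolysis of the O-4 acetate, a vinylogous mixed anhydride that is far more electrophilic than the two aryl acetates.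

Step 6
Reactants: 9 hispidin 3',4'-diacetate
Product: 10 6-[(E)-2-(3,4-diacetoxyphenyl)ethenyl]-3-diazo-2H-pyran-2,4(3H)-dione
Conditions: 4-acetamidobenzenesulfonyl azide (1.1 equiv), Et3N, MeCN, 0 °C to rt, dark
Reagents that add atoms: 4-acetamidobenzenesulfonyl azide, CC(=O)Nc1ccc(cc1)S(=O)(=O)N=[N+]=[N-]
Why: Regitz diazo transfer to the acidic C-3 of a 4-hydroxy-2-pyrone, a known substrate class; aryl acetates tolerate Et3N in an aprotic solvent.

Step 7
Reactants: 10 3-diazopyran-2,4-dione; 6 4-acetoxy-6-styryl-2-pyrone (1.5 equiv, excess recovered)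
Product: 12 (2S,3S)-3-(4-acetoxy-2-oxo-2H-pyran-6-yl)-2-[3,4-bis(tert-butyldimethylsilyloxy)phenyl]-6-[(E)-2-(3,4-diacetoxyphenyl)ethenyl]-2,3-dihydro-4H-furo[3,2-c]pyran-4-one, via spirocyclopropane 11 (not isolated)
Conditions: Rh2(NTTL)4 (dirhodium tetrakis[N-(1,8-naphthaloyl)-tert-leucinate], 2 mol %, enantiomer giving (2S,3S)-12), 4 Å MS, PhCF3, 40 °C, 10 added over 6 h; then 60 °C, 2 h
Reagents that add atoms: none
Why: Proposed new method: loss of N2 from 10 on the divalent-rhodium dimer makes its C-3 an electrophilic, catalyst-bound carbene carbon that is attacked by the alkene of 6 at the carbon next to ring B; [2+1] closure gives the donor-acceptor spirocyclopropane 11, whose strain is released by heterolysis of the bond between the spiro and the benzylic carbon (push from the para silyloxy group of ring D, pull from the 1,3-dicarbonyl unit that regains the 2-pyrone of ring A), and the former ketone oxygen then captures the quinoid benzylic cation to form O-1–C-2. The closest known reaction types are the Rh2(OAc)4-catalysed formal [3+2] cycloaddition of 3-diazopyran-2,4-diones and other cyclic 2-diazo-1,3-dicarbonyls with styrenes to give 2,3-dihydrofurans, the Rh2(NTTL)4-catalysed enantioselective cyclopropanation with the cyclic diacceptor carbene derived from Meldrum's acid, and the Cloke-Wilson rearrangement; what is new is the enantioselective version on a 1,2-disubstituted push-pull styrylpyrone. The temporary three-membered ring closes by [2+1] carbene transfer and ring C closes 5-exo-trig. C-3 is set (S) in the C–C bond-forming event by the chiral carboxylate pocket (attack on the Si face of that alkene carbon) and keeps all four of its bonds afterwards, whereas C-2 is set (S) by substrate control because the reversible O-1–C-2 closure settles trans to the ring B substituent. Chemoselectivity among the C=C bonds is secured by the protecting groups: silyl ethers keep ring D a donor, while the acetates on ring E and on O-4 of ring B switch off the styryl group of 10 and of 12 and C-3 of ring B. Regioselectivity follows from the push-pull polarisation of the alkene, and closure through the ketone rather than the lactone oxygen gives the more stable 4-alkoxy-2-pyrone and is corrected by the same reversibility.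

Step 8
Reactants: 12 protected dimer
Product: 14 hypholomine B, via bis-TBS ether 13 (not isolated)
Conditions: NH4OAc (excess), MeOH–THF–H2O, rt, Ar; then KHF2, rt
Reagents that add atoms: none
Why: Ammonium acetate-mediated transesterification removes the three acetates at neutral pH while ring D is still silylated, so no para-phenoxide can expel O-1, and KHF2 then cleaves the phenolic silyl ethers under weakly acidic conditions, so neither stereocentre is touched.

## Compound list

1 | 3,4-dihydroxybenzaldehyde | O=Cc1ccc(O)c(O)c1 | starting material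
2 | 3,4-bis(tert-butyldimethylsilyloxy)benzaldehyde | O=Cc1ccc(O[Si](C)(C)C(C)(C)C)c(O[Si](C)(C)C(C)(C)C)c1 | intermediate
3 | 4-hydroxy-6-methyl-2H-pyran-2-one (triacetic acid lactone) | Cc1cc(O)cc(=O)o1 | starting material
4 | rac-6-{2-[3,4-bis(TBS-oxy)phenyl]-2-hydroxyethyl}-4-hydroxy-2H-pyran-2-one (racemic carbinol) | O=c1cc(O)cc(CC(O)c2ccc(O[Si](C)(C)C(C)(C)C)c(O[Si](C)(C)C(C)(C)C)c2)o1 | intermediate
5 | 6-{(E)-2-[3,4-bis(TBS-oxy)phenyl]ethenyl}-4-hydroxy-2H-pyran-2-one | O=c1cc(O)cc(/C=C/c2ccc(O[Si](C)(C)C(C)(C)C)c(O[Si](C)(C)C(C)(C)C)c2)o1 | intermediate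
6 | 6-{(E)-2-[3,4-bis(TBS-oxy)phenyl]ethenyl}-2-oxo-2H-pyran-4-yl acetate | CC(=O)Oc1cc(/C=C/c2ccc(O[Si](C)(C)C(C)(C)C)c(O[Si](C)(C)C(C)(C)C)c2)oc(=O)c1 | intermediate
7 | hispidin | O=c1cc(O)cc(/C=C/c2ccc(O)c(O)c2)o1 | intermediate
8 | hispidin triacetate | CC(=O)Oc1cc(/C=C/c2ccc(OC(C)=O)c(OC(C)=O)c2)oc(=O)c1 | intermediate
9 | hispidin 3',4'-diacetate | O=c1cc(O)cc(/C=C/c2ccc(OC(C)=O)c(OC(C)=O)c2)o1 | intermediate
10 | 6-[(E)-2-(3,4-diacetoxyphenyl)ethenyl]-3-diazo-2H-pyran-2,4(3H)-dione | [N-]=[N+]=C1C(=O)C=C(/C=C/c2ccc(OC(C)=O)c(OC(C)=O)c2)OC1=O | intermediate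
11 | trans-(1S,2R)-1-[3,4-bis(TBS-oxy)phenyl]-2-(4-acetoxy-2-oxo-2H-pyran-6-yl)-6-[(E)-2-(3,4-diacetoxyphenyl)ethenyl]-5-oxaspiro[2.5]oct-6-ene-4,8-dione (spiro carbon drawn 3S; its configuration is lost on ring expansion) | O=C1C=C(/C=C/c2ccc(OC(C)=O)c(OC(C)=O)c2)OC(=O)[C@]13[C@H](c2ccc(O[Si](C)(C)C(C)(C)C)c(O[Si](C)(C)C(C)(C)C)c2)[C@H]3c2cc(OC(C)=O)cc(=O)o2 | intermediate
12 | (2S,3S)-3-(4-acetoxy-2-oxo-2H-pyran-6-yl)-2-[3,4-bis(TBS-oxy)phenyl]-6-[(E)-2-(3,4-diacetoxyphenyl)ethenyl]-2,3-dihydro-4H-furo[3,2-c]pyran-4-one | O=c1cc(OC(C)=O)cc([C@H]2c3c(cc(/C=C/c4ccc(OC(C)=O)c(OC(C)=O)c4)oc3=O)O[C@@H]2c2ccc(O[Si](C)(C)C(C)(C)C)c(O[Si](C)(C)C(C)(C)C)c2)o1 | intermediate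
13 | (2S,3S)-2-[3,4-bis(TBS-oxy)phenyl]-6-[(E)-2-(3,4-dihydroxyphenyl)ethenyl]-3-(4-hydroxy-2-oxo-2H-pyran-6-yl)-2,3-dihydro-4H-furo[3,2-c]pyran-4-one | O=c1cc(O)cc([C@H]2c3c(cc(/C=C/c4ccc(O)c(O)c4)oc3=O)O[C@@H]2c2ccc(O[Si](C)(C)C(C)(C)C)c(O[Si](C)(C)C(C)(C)C)c2)o1 | intermediate
14 | hypholomine B, (2S,3S)-2-(3,4-dihydroxyphenyl)-6-[(E)-2-(3,4-dihydroxyphenyl)ethenyl]-3-(4-hydroxy-2-oxo-2H-pyran-6-yl)-2,3-dihydro-4H-furo[3,2-c]pyran-4-one | O=c1cc(O)cc([C@H]2c3c(cc(/C=C/c4ccc(O)c(O)c4)oc3=O)O[C@@H]2c2ccc(O)c(O)c2)o1 | target

## Step count and risks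

Total step count: 8.
Longest linear sequence: 7 (steps 1, 2, 3, 5, 6, 7, 8).

**Step 7.**
- *What may go wrong:* carbene transfer to the hindered 1,2-disubstituted push-pull alkene may be slower than unproductive decay of the carbene, and the catalyst may discriminate poorly between the alkene faces.
- *Fallback (known chemistry):* it sets out from pyrone 9 and alkene 6. Mn(OAc)3·2H2O (2.2 equiv) in AcOH at 60 °C effects the oxidative radical [3+2] cycloaddition of the 1,3-dicarbonyl unit of 9 to the alkene. The radical adds next to ring B, a second trivalent manganese oxidises the benzylic radical, and O-1–C-2 closes. The same protecting-group bias applies.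
- This should give trans-configured 12 as the racemate, that is, together with its (2R,3R)-enantiomer F1. Preparative supercritical-fluid chromatography on a chiral stationary phase separates the two, and the route is rejoined at 12.

**Step 8.**
- *What may go wrong:* once the para-hydroxy group of ring D is free, O-1 may be expelled through a quinone methide and that species may be captured by methanol. The two catechols may also oxidise in air, and the very polar product may be lost on chromatography.
- *Fallback:* it sets out from 12. A one-pot silyl-to-acetyl exchange (Bu4NF, Ac2O, THF, 0 °C) gives hypholomine B pentaacetate F2. This non-polar, air-stable compound can be purified, and enriched in one enantiomer, by crystallisation.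
- Lipase-catalysed alcoholysis of the kind known for polyphenol peracetates (immobilised Candida antarctica lipase B, n-BuOH, t-BuOMe–THF, 35 °C) then releases the five hydroxy groups at neutral pH. The route is rejoined at 14.

**Step 3.**
- *What may go wrong:* the benzylic cation may be captured intermolecularly by the nucleophilic C-3 of a second pyrone, and the acid may cause partial desilylation.
- *Fallback:* it sets out from 4 and avoids any cation. Ac2O and pyridine convert 4 into the racemic bis-acetate F3. DBU (CH2Cl2, 0 °C) then removes the acidic proton next to C-6 of the pyrone and expels the benzylic acetate by E1cB elimination, and the route is rejoined at 6.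
- The compound 5 needed for step 5 is obtained from 6 by brief methanolysis (MeOH, catalytic pyridine).

## Further compounds

F1 | step 7 | (2R,3R)-enantiomer of 12 | O=c1cc(OC(C)=O)cc([C@@H]2c3c(cc(/C=C/c4ccc(OC(C)=O)c(OC(C)=O)c4)oc3=O)O[C@H]2c2ccc(O[Si](C)(C)C(C)(C)C)c(O[Si](C)(C)C(C)(C)C)c2)o1
F2 | step 8 | hypholomine B pentaacetate (2S,3S) | O=c1cc(OC(C)=O)cc([C@H]2c3c(cc(/C=C/c4ccc(OC(C)=O)c(OC(C)=O)c4)oc3=O)O[C@@H]2c2ccc(OC(C)=O)c(OC(C)=O)c2)o1
F3 | step 3 | rac-6-{2-acetoxy-2-[3,4-bis(TBS-oxy)phenyl]ethyl}-2-oxo-2H-pyran-4-yl acetate | CC(=O)Oc1cc(CC(OC(C)=O)c2ccc(O[Si](C)(C)C(C)(C)C)c(O[Si](C)(C)C(C)(C)C)c2)oc(=O)c1
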